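# Synthesis plan for the 36-membered nonahydroxy macrolactone 44 by ring closure at C20–C21

Locants C1–C40 are those of the target chain (C1 = lactone carbonyl, O35 = ring oxygen, C36–C40 = side chain). TBS = tert-butyldimethylsilyl, PMB = 4-methoxybenzyl, Ipc = isopinocampheyl. The target 44 is (3R,5R,9R,13S,17S,21R,25S,27S,29S,33S,35R,36S). Drawn as a zigzag with C1 at the left and the odd-numbered carbons at the lower vertices, 3-Me, O5, O9, O17, O25, O27, O33 and 36-Me sit on wedges and O13, O21, O29 and O35 on hashed bonds. CIP labels of untouched centres change along the route when remote groups change rank (C9, C13, C17, C27), so the SMILES strings are authoritative.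

## The problem

The target 44 contains one ring only, a 36-membered lactone (C1 to C35 plus O35), with a hexan-2-yl branch (C36–C40) on the carbinol carbon C35. The task is therefore to build a saturated forty-carbon chain with twelve stereocentres and to close one very large ring. From C5 to C21 the carbinols are separated by three methylenes (C5, C9, C13, C17, C21), too far apart for one centre to direct the next, so each must be set by a chiral reagent or catalyst. The C25/C27/C29 triad (syn, then anti), the C33/C35 pair (anti) and the adjacent C35/C36 pair (anti) are close enough for substrate control, but the mixed pattern is set more safely by reagent control; only C3 is best bought. Sensitive points are the lactone (hydrolysis, or acyl shift to the 1,3-related O33 under base), the β-silyloxy aldehydes that arise when a 1,3-diol is extended (elimination), a C1 ester facing a free O5 (δ-lactone formation), and the nonaol itself, which must be unveiled last. The feature that makes the key step possible is C21: it lies across the ring from the C1–O35 ester, it is a secondary carbinol, and C18, C19 and C20 on its C1 side are plain methylenes. An (E)-C19=C20 alkene beside a C21 hydroxyl is exactly what an alkenylmetal addition to a C21 aldehyde leaves, and it vanishes on hydrogenation. Both reacting carbons are unbranched, and the hindered O35 ester can be made beforehand, intermolecularly.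

## Retrosynthesis

**44 ⇒ 43 ⇒ 42 (no skeletal bond cut).** The nine hydroxyls are traced back to eight TBS ethers and one free C21 hydroxyl (43), and the C18–C20 methylenes to the (E)-C19=C20 alkene of allylic alcohol 42. One protecting-group type keeps the end game at two steps. The forward reactions must saturate an allylic alcohol without C–O hydrogenolysis and remove silicon without moving the acyl group.

**42 ⇒ 41 (C20–C21 cut, ring opened).** Cutting here rather than at the C1–O35 ester puts the ring closure at two unhindered carbons and lets it create the C21 carbinol, which no neighbouring centre could control anyway. Cuts at C19–C20 or C21–C22 would not map onto a carbonyl addition that leaves only methylenes after hydrogenation. Precursor 41 is an open chain with a C20 iodoalkene and a C21 aldehyde. The forward nickel/chromium-mediated addition must be chemoselective, retain the E geometry, close a 36-membered ring and select one aldehyde face through a chiral ligand on chromium.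

**41 ⇒ 40 ⇒ 39 ⇒ 18 + 37 (C1–O35 ester cut).** The aldehyde is carried as a PMB-protected primary alcohol (39, freed in 40), the only group in the molecule that oxidative debenzylation can single out. Cutting the ester divides the chain into two twenty-carbon halves, acid 18 (C1–C20) and alcohol 37 (C21–C40). Forming this bond intermolecularly is preferred to a terminal macrolactonization because O35 is flanked by the C36 branch; the forward step is an activated-ester acylation of a hindered secondary alcohol.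

**18 ⇒ 17 ⇒ 15 ⇒ 14 ⇒ 12 + 13 (C17–C18 cut; iodoalkene from alkyne).** The (E)-iodoalkene of 17/18 comes from the terminal alkyne of 15 by hydrozirconation–iodination. The homopropargylic carbinol 14 comes from aldehyde 12 and allenylboronate 13, so C18–C20 and the C17 centre arrive in one catalytic step. An allylation followed by two-step conversion of the alkene to the iodoalkene is the longer neighbour. The forward propargylation must be enantioselective on an unbranched aldehyde.

**12 ⇒ 11 ⇒ 10 ⇒ 9 ⇒ 8 ⇒ 7 ⇒ 6 ⇒ 5 ⇒ 4 ⇒ 3 ⇒ 2 ⇒ 1 (C16–C17, C13–C14, C12–C13, C9–C10, C8–C9 and C5–C6 cut in turn).** Each 1,5-unit is removed as one allyl group plus one carbon. A terminal alkene (11, 8, 5) is hydroformylated to the next aldehyde (12, 9, 6), and each aldehyde (9, 6, 3) is allylated by a pinene-derived allylborane (10, 7, 4) and silylated. This repeats three times and ends at aldehyde 3, made in two steps from the commercial hemiester 1, which supplies C1–C5 and the C3 methyl centre. Cuts inside the methylene runs would need stoichiometric phosphorus or sulfur chemistry and a later hydrogenation. The forward steps need linear-selective hydroformylation and reagent-controlled allylation.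

**37 ⇒ 36 ⇒ 34 + 35, and 34 ⇒ 33 (C38–C39 and C35–C36 cut).** The butyl terminus is simplified to the vinyl group of 34 plus two carbons from alkene 35 (cross-metathesis, then hydrogenation of 36). Alcohol 34 is the anti-crotylation product of aldehyde 33, which sets C35 and C36 together. Because the chain is built towards C35, the hydroxyl that must later be acylated is formed last and never needs a protecting group. Starting from a 2-methylhexanal unit would reverse the direction and cost an extra protecting group on O35.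

**33 ⇒ 32 ⇒ 31 ⇒ 30 ⇒ 29 ⇒ 28 ⇒ 27 ⇒ 26 ⇒ 25 ⇒ 24 ⇒ 23 ⇒ 22 ⇒ 21 ⇒ 20 ⇒ 19 (C33–C34, C32–C33, C29–C30, C27–C28 and C25–C26 cut in turn).** The same allylborane logic is used. A 1,3-relationship is extended by ozonolysis of the allyl group (32 ⇒ 33, 26 ⇒ 27, 23 ⇒ 24) and the 1,5-relationship C29/C33 by hydroformylation (29 ⇒ 30). Every carbinol (C33, C29, C27, C25) comes from an allylation whose face is chosen by the reagent. The sequence ends at aldehyde 21, made from pentane-1,5-diol 19 by monoprotection and oxidation. The forward allylations must override the weak 1,3-bias of β-silyloxy aldehydes.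

## Roads not taken

**Alternative 1: two-directional catalytic allylation of the C2-symmetric core.**
- Cut: C8–C9 and C21–C22 together (and before them C12–C13 and C17–C18).
- Forward key step: the C9–C21 segment of 44 is C2-symmetric about C15, so diol 19 could be allylated at both ends by a chiral iridium catalyst from the alcohol oxidation state, extended at both ends and allylated twice more to give diene diol A1.
- Merits: two C–C bonds and two carbinols per operation, no discrete aldehydes, catalytic chirality, and enantiopurity amplified in the doubly allylated products. The nineteen-carbon core would need about six steps, clearly fewer than the chosen route spends on the same carbinols.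
- Weak points: the two ends of A1 are homotopic, but 44 continues differently on each side, so the symmetry must be broken by a statistical mono-functionalization of an advanced intermediate. C5 and C25 lie outside the symmetric segment. The ring closure is left open and would most likely be a lactonization onto the hindered O35.
- Comparison: for the 1,5-polyol this road is better in step count. The chosen plan offers in return no statistical step, fragment ends differentiated from the first step, and a ring closure that also creates C21.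

**Alternative 2: silicon tether and ring-closing metathesis at C23=C24.**
- Cut: C23–C24, after O21 of a C1–C23 homoallylic alcohol and O25 of a C24–C40 allylic alcohol are linked through a diisopropylsilylene unit.
- Forward key step: a ruthenium alkylidene closes the eight-membered dioxasilacyclooctene A2 with a Z alkene; fluoride and hydrogen later remove tether and alkene.
- Merits: the chain is joined near its middle from two halves of similar size. C21 and C25 are made beforehand by reliable carbonyl additions, so no stereocentre depends on the coupling. Metathesis tolerates every group present.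
- Weak points: the unsymmetrical bis-alkoxysilane must be assembled stepwise from two advanced secondary alcohols, with losses to symmetrical by-products. Eight-membered ring closure competes with dimerization. O21 and O25 must be re-protected after tether removal. The macrocycle still has to be closed at the hindered C35 hydroxyl after unmasking both ends of A2.
- Comparison: this road is stronger on stereochemical security at C21, which in the chosen plan rests on a ligand-controlled addition. The chosen plan answers with an oxidation–reduction correction at C21, and it needs no tether chemistry and no separate macrolactonization.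

**Alternative 3: dithiane linchpin at C27.**
- Cut: C26–C27 and C27–C28 in one flask.
- Forward key step: the lithium anion of silyl dithiane A4 opens a C25–C26 epoxide, the alkoxide triggers a 1,4-silyl shift to O25, and the new C27 anion opens a C28–C29 epoxide to give A3.
- Merits: the most convergent of the four roads, with two C–C bonds formed in one operation, C25 and C29 taken from terminal epoxides of high enantiopurity, and O25/O29 differentiated automatically.
- Weak points: C27 emerges as a masked ketone, so dithiane removal in the presence of seven silyl ethers and two PMB ethers, and a hydroxyl-directed reduction, are added; C27 is then set late by substrate control. The first epoxide carries the whole C1–C24 polyol and must survive an organolithium and the polar co-solvent that triggers the silyl shift. Two enantiopure epoxides flanked by 1,3-oxygenation must be prepared. The ring again awaits a terminal lactonization.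
- Comparison: on convergence this road beats the chosen one, whose alcohol half is linear. The chosen plan offers in return one protecting-group type, no redox detour at C27, and two steps after ring closure.

Key step: step 35

Assumption: the facial senses used for the pinene-derived allyl- and crotylboranes and for the binaphthyl phosphoric acid of step 12 are taken as those established for unbranched aliphatic aldehydes; each is to be checked by Mosher ester analysis at first use, and the antipodal reagent is used if a sense proves reversed. The enantiomer of the oxazoline–sulfonamide ligand of step 35 is chosen so that the drawn C21 configuration is formed, which is likewise to be checked by Mosher ester analysis.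

Assumption: hemiester 1 and both antipodes of B-allyldiisopinocampheylborane are taken as purchasable reagents.

## Route

Step 1
Reactants: 1 (3R)-5-methoxy-3-methyl-5-oxopentanoic acid (methyl hydrogen (R)-3-methylglutarate)
Product: 2 methyl (3R)-5-hydroxy-3-methylpentanoate
Conditions: BH3·SMe2, THF, 0 °C to rt; MeOH quench
Reagents that add atoms: none
Why: Chemoselective borane reduction: the free carboxylic acid is reduced far faster than the methyl ester, so the acid end becomes C5 and the ester remains as C1; C3 is not touched.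

Step 2
Reactants: 2 methyl (3R)-5-hydroxy-3-methylpentanoate
Product: 3 methyl (3R)-3-methyl-5-oxopentanoate
Conditions: Dess–Martin periodinane, NaHCO3, CH2Cl2, 0 °C to rt
Reagents that add atoms: none
Why: Periodinane oxidation of a primary alcohol stops at the aldehyde; the buffered, non-aqueous medium avoids lactonization of 2, and the volatile aldehyde is used as a solution.

Step 3
Reactants: 3 methyl (3R)-3-methyl-5-oxopentanoate
Product: 4 methyl (3R,5R)-5-hydroxy-3-methyloct-7-enoate
Conditions: B-allyldiisopinocampheylborane from (−)-α-pinene, Et2O, −78 °C; then pH 7 phosphate buffer, MeOH, 30% H2O2, 0 °C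
Reagents that add atoms: B-allyldiisopinocampheylborane from (−)-α-pinene, C=CCB([C@H]1C[C@H]2C[C@@H]([C@@H]1C)C2(C)C)[C@H]1C[C@H]2C[C@@H]([C@@H]1C)C2(C)C
Why: Brown allylation through a closed chair transition state in which the isopinocampheyl groups select the aldehyde face and so set C5 (C5–C6 formed); the ester is inert at −78 °C, and the buffered cold work-up with immediate silylation keeps the δ-hydroxy ester from closing to the lactone.

Step 4
Reactants: 4 methyl (3R,5R)-5-hydroxy-3-methyloct-7-enoate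
Product: 5 methyl (3R,5R)-5-(TBS-oxy)-3-methyloct-7-enoate
Conditions: TBSOTf, 2,6-lutidine, CH2Cl2, −78 to 0 °C
Reagents that add atoms: tert-butyldimethylsilyl triflate, CC(C)(C)[Si](C)(C)OS(=O)(=O)C(F)(F)F
Why: Silylation of a secondary alcohol with a silyl triflate and a hindered base is fast at low temperature and outruns lactonization; O5 is now blocked for the rest of the route.

Step 5
Reactants: 5 methyl (3R,5R)-5-(TBS-oxy)-3-methyloct-7-enoate
Product: 6 methyl (3R,5R)-5-(TBS-oxy)-3-methyl-9-oxononanoate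
Conditions: Rh(acac)(CO)2 (1 mol%), Xantphos (2 mol%), CO/H2 (1:1, 10 bar), toluene, 70 °C
Reagents that add atoms: carbon monoxide, [C-]#[O+]
Why: Linear-selective rhodium-catalysed hydroformylation with a wide-bite-angle diphosphine adds C9 to the terminal carbon at the aldehyde oxidation state (C8–C9 formed); ester and silyl ether are inert.

Step 6
Reactants: 6 methyl (3R,5R)-5-(TBS-oxy)-3-methyl-9-oxononanoate
Product: 7 methyl (3R,5R,9S)-5-(TBS-oxy)-9-hydroxy-3-methyldodec-11-enoate
Conditions: B-allyldiisopinocampheylborane from (−)-α-pinene, Et2O, −78 °C; then pH 7 buffer, MeOH, 30% H2O2, 0 °C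
Reagents that add atoms: B-allyldiisopinocampheylborane from (−)-α-pinene, C=CCB([C@H]1C[C@H]2C[C@@H]([C@@H]1C)C2(C)C)[C@H]1C[C@H]2C[C@@H]([C@@H]1C)C2(C)C
Why: Brown allylation (C9–C10 formed); C9 is set by the reagent alone, since C5 is four carbons away and exerts no bias.

Step 7
Reactants: 7 methyl (3R,5R,9S)-5-(TBS-oxy)-9-hydroxy-3-methyldodec-11-enoate
Product: 8 methyl (3R,5R,9S)-5,9-bis(TBS-oxy)-3-methyldodec-11-enoate
Conditions: TBSOTf, 2,6-lutidine, CH2Cl2, −78 to 0 °C
Reagents that add atoms: tert-butyldimethylsilyl triflate, CC(C)(C)[Si](C)(C)OS(=O)(=O)C(F)(F)F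
Why: Standard silyl triflate protection of a secondary homoallylic alcohol.

Step 8
Reactants: 8 methyl (3R,5R,9S)-5,9-bis(TBS-oxy)-3-methyldodec-11-enoate
Product: 9 methyl (3R,5R,9S)-5,9-bis(TBS-oxy)-3-methyl-13-oxotridecanoate
Conditions: Rh(acac)(CO)2 (1 mol%), Xantphos (2 mol%), CO/H2 (1:1, 10 bar), toluene, 70 °C
Reagents that add atoms: carbon monoxide, [C-]#[O+]
Why: Linear-selective hydroformylation as in step 5 (C12–C13 formed).

Step 9
Reactants: 9 methyl (3R,5R,9S)-5,9-bis(TBS-oxy)-3-methyl-13-oxotridecanoate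
Product: 10 methyl (3R,5R,9R,13R)-5,9-bis(TBS-oxy)-13-hydroxy-3-methylhexadec-15-enoate
Conditions: B-allyldiisopinocampheylborane from (+)-α-pinene, Et2O, −78 °C; then pH 7 buffer, MeOH, 30% H2O2, 0 °C
Reagents that add atoms: B-allyldiisopinocampheylborane from (+)-α-pinene, C=CCB([C@@H]1C[C@@H]2C[C@H]([C@H]1C)C2(C)C)[C@@H]1C[C@@H]2C[C@H]([C@H]1C)C2(C)C
Why: Brown allylation with the antipodal reagent gives the opposite face at C13 (hashed O13, C13–C14 formed); reagent control only.

Step 10
Reactants: 10 methyl (3R,5R,9R,13R)-5,9-bis(TBS-oxy)-13-hydroxy-3-methylhexadec-15-enoate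
Product: 11 methyl (3R,5R,9R,13R)-5,9,13-tris(TBS-oxy)-3-methylhexadec-15-enoate
Conditions: TBSOTf, 2,6-lutidine, CH2Cl2, −78 to 0 °C
Reagents that add atoms: tert-butyldimethylsilyl triflate, CC(C)(C)[Si](C)(C)OS(=O)(=O)C(F)(F)F
Why: Standard silyl triflate protection.

Step 11
Reactants: 11 methyl (3R,5R,9R,13R)-5,9,13-tris(TBS-oxy)-3-methylhexadec-15-enoate
Product: 12 methyl (3R,5R,9R,13R)-5,9,13-tris(TBS-oxy)-3-methyl-17-oxoheptadecanoate
Conditions: Rh(acac)(CO)2 (1 mol%), Xantphos (2 mol%), CO/H2 (1:1, 10 bar), toluene, 70 °C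
Reagents that add atoms: carbon monoxide, [C-]#[O+]
Why: Linear-selective hydroformylation as in step 5 (C16–C17 formed).

Step 12
Reactants: 12 methyl (3R,5R,9R,13R)-5,9,13-tris(TBS-oxy)-3-methyl-17-oxoheptadecanoate; 13 allenylboronic acid pinacol ester
Product: 14 methyl (3R,5R,9R,13S,17S)-5,9,13-tris(TBS-oxy)-17-hydroxy-3-methylicos-19-ynoate
Conditions: (R)-3,3′-bis(2,4,6-triisopropylphenyl)-1,1′-binaphthyl-2,2′-diyl hydrogen phosphate (10 mol%), 4 Å molecular sieves, toluene, −20 °C; aqueous work-up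
Reagents that add atoms: none
Why: Chiral Brønsted acid-catalysed propargylation: the phosphoric acid binds the boronate oxygen and the formyl hydrogen, and the allenyl group is delivered through a six-membered transition state with allenyl-to-propargyl transposition (C17–C18 formed); the catalyst sets C17.

Step 13
Reactants: 14 methyl (3R,5R,9R,13S,17S)-5,9,13-tris(TBS-oxy)-17-hydroxy-3-methylicos-19-ynoate
Product: 15 methyl (3R,5R,9R,13R,17S)-5,9,13,17-tetrakis(TBS-oxy)-3-methylicos-19-ynoate
Conditions: TBSOTf, 2,6-lutidine, CH2Cl2, −78 to 0 °C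
Reagents that add atoms: tert-butyldimethylsilyl triflate, CC(C)(C)[Si](C)(C)OS(=O)(=O)C(F)(F)F
Why: Standard silyl triflate protection; the terminal alkyne is unaffected under the buffered conditions.

Step 14
Reactants: 15 methyl (3R,5R,9R,13R,17S)-5,9,13,17-tetrakis(TBS-oxy)-3-methylicos-19-ynoate
Product: 17 methyl (3R,5R,9R,13R,17S,19E)-5,9,13,17-tetrakis(TBS-oxy)-20-iodo-3-methylicos-19-enoate, via alkenylzirconocene 16 (not isolated)
Conditions: Cp2Zr(H)Cl, THF, rt; then I2, 0 °C
Reagents that add atoms: zirconocene chloride hydride (zirconium remains in 16 only), [H][Zr](Cl)(C1C=CC=C1)C1C=CC=C1; iodine, II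
Why: Hydrozirconation–iodination: syn addition of Zr–H places zirconium on the terminal carbon, and iodinolysis with retention gives the (E)-iodoalkene only; alkyne insertion is much faster than attack on the methyl ester.

Step 15
Reactants: 17 methyl (3R,5R,9R,13R,17S,19E)-5,9,13,17-tetrakis(TBS-oxy)-20-iodo-3-methylicos-19-enoate
Product: 18 (3R,5R,9R,13R,17S,19E)-5,9,13,17-tetrakis(TBS-oxy)-20-iodo-3-methylicos-19-enoic acid
Conditions: LiOH·H2O, THF/MeOH/H2O, rt; then 0.5 M HCl to pH 4, 0 °C
Reagents that add atoms: lithium hydroxide, [Li+].[OH-]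
Why: Saponification of an unhindered methyl ester; iodoalkene and secondary silyl ethers tolerate hydroxide at room temperature, and C3 is β to the carbonyl and cannot epimerize.

Step 16
Reactants: 19 pentane-1,5-diol
Product: 20 5-(PMB-oxy)pentan-1-ol
Conditions: 19 (3 equiv), NaH, 4-methoxybenzyl chloride, Bu4NI (cat.), THF/DMF, 0 °C to rt
Reagents that add atoms: 4-methoxybenzyl chloride, COc1ccc(CCl)cc1
Why: Williamson monoetherification; excess diol suppresses the bis-ether, and the PMB group is the one ether that can later be removed oxidatively beside eight silyl ethers.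

Step 17
Reactants: 20 5-(PMB-oxy)pentan-1-ol
Product: 21 5-(PMB-oxy)pentanal
Conditions: Dess–Martin periodinane, NaHCO3, CH2Cl2, 0 °C to rt
Reagents that add atoms: none
Why: Periodinane oxidation of the primary alcohol to the aldehyde; the benzylic ether is inert.

Step 18
Reactants: 21 5-(PMB-oxy)pentanal
Product: 22 (4S)-8-(PMB-oxy)oct-1-en-4-ol
Conditions: B-allyldiisopinocampheylborane from (−)-α-pinene, Et2O, −78 °C; then pH 7 buffer, MeOH, 30% H2O2, 0 °C
Reagents that add atoms: B-allyldiisopinocampheylborane from (−)-α-pinene, C=CCB([C@H]1C[C@H]2C[C@@H]([C@@H]1C)C2(C)C)[C@H]1C[C@H]2C[C@@H]([C@@H]1C)C2(C)C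
Why: Brown allylation (C25–C26 formed); the reagent sets C25.

Step 19
Reactants: 22 (4S)-8-(PMB-oxy)oct-1-en-4-ol
Product: 23 (4S)-4-(TBS-oxy)-8-(PMB-oxy)oct-1-ene
Conditions: TBSOTf, 2,6-lutidine, CH2Cl2, −78 to 0 °C
Reagents that add atoms: tert-butyldimethylsilyl triflate, CC(C)(C)[Si](C)(C)OS(=O)(=O)C(F)(F)F
Why: Standard silyl triflate protection; the base keeps the PMB ether intact.

Step 20
Reactants: 23 (4S)-4-(TBS-oxy)-8-(PMB-oxy)oct-1-ene
Product: 24 (3S)-3-(TBS-oxy)-7-(PMB-oxy)heptanal
Conditions: O3, CH2Cl2, −78 °C, stopped at first persistent blue; then PPh3, −78 °C to rt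
Reagents that add atoms: ozone, [O-][O+]=O
Why: Ozonolysis with reductive work-up cleaves the terminal alkene to the C27 aldehyde; the electron-rich arene survives if ozone is not overdosed, and the β-silyloxy aldehyde is used crude to avoid elimination.

Step 21
Reactants: 24 (3S)-3-(TBS-oxy)-7-(PMB-oxy)heptanal
Product: 25 (4R,6S)-6-(TBS-oxy)-10-(PMB-oxy)dec-1-en-4-ol
Conditions: B-allyldiisopinocampheylborane from (−)-α-pinene, Et2O, −78 °C; then pH 7 buffer, MeOH, 30% H2O2, 0 °C
Reagents that add atoms: B-allyldiisopinocampheylborane from (−)-α-pinene, C=CCB([C@H]1C[C@H]2C[C@@H]([C@@H]1C)C2(C)C)[C@H]1C[C@H]2C[C@@H]([C@@H]1C)C2(C)C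
Why: Brown allylation (C27–C28 formed); the closed transition state makes the reagent, not the β-silyloxy group, decide the face, giving the 1,3-syn relationship of O25 and O27.

Step 22
Reactants: 25 (4R,6S)-6-(TBS-oxy)-10-(PMB-oxy)dec-1-en-4-ol
Product: 26 (4R,6S)-4,6-bis(TBS-oxy)-10-(PMB-oxy)dec-1-ene
Conditions: TBSOTf, 2,6-lutidine, CH2Cl2, −78 to 0 °C
Reagents that add atoms: tert-butyldimethylsilyl triflate, CC(C)(C)[Si](C)(C)OS(=O)(=O)C(F)(F)F
Why: Standard silyl triflate protection.

Step 23
Reactants: 26 (4R,6S)-4,6-bis(TBS-oxy)-10-(PMB-oxy)dec-1-ene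
Product: 27 (3S,5S)-3,5-bis(TBS-oxy)-9-(PMB-oxy)nonanal
Conditions: O3, CH2Cl2, −78 °C, stopped at first persistent blue; then PPh3, −78 °C to rt
Reagents that add atoms: ozone, [O-][O+]=O
Why: Ozonolysis with reductive work-up as in step 20, giving the C29 aldehyde.

Step 24
Reactants: 27 (3S,5S)-3,5-bis(TBS-oxy)-9-(PMB-oxy)nonanal
Product: 28 (4S,6R,8S)-6,8-bis(TBS-oxy)-12-(PMB-oxy)dodec-1-en-4-ol
Conditions: B-allyldiisopinocampheylborane from (+)-α-pinene, Et2O, −78 °C; then pH 7 buffer, MeOH, 30% H2O2, 0 °C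
Reagents that add atoms: B-allyldiisopinocampheylborane from (+)-α-pinene, C=CCB([C@@H]1C[C@@H]2C[C@H]([C@H]1C)C2(C)C)[C@@H]1C[C@@H]2C[C@H]([C@H]1C)C2(C)C
Why: Brown allylation with the antipodal reagent (C29–C30 formed) sets C29 anti to O27 under reagent control.

Step 25
Reactants: 28 (4S,6R,8S)-6,8-bis(TBS-oxy)-12-(PMB-oxy)dodec-1-en-4-ol
Product: 29 (4S,6S,8S)-4,6,8-tris(TBS-oxy)-12-(PMB-oxy)dodec-1-ene
Conditions: TBSOTf, 2,6-lutidine, CH2Cl2, −78 to 0 °C
Reagents that add atoms: tert-butyldimethylsilyl triflate, CC(C)(C)[Si](C)(C)OS(=O)(=O)C(F)(F)F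
Why: Standard silyl triflate protection.

Step 26
Reactants: 29 (4S,6S,8S)-4,6,8-tris(TBS-oxy)-12-(PMB-oxy)dodec-1-ene
Product: 30 (5S,7S,9S)-5,7,9-tris(TBS-oxy)-13-(PMB-oxy)tridecanal
Conditions: Rh(acac)(CO)2 (1 mol%), Xantphos (2 mol%), CO/H2 (1:1, 10 bar), toluene, 70 °C
Reagents that add atoms: carbon monoxide, [C-]#[O+]
Why: Linear-selective hydroformylation (C32–C33 formed) supplies the three-methylene spacer C30–C32 and the C33 aldehyde in one step; ethers are inert.

Step 27
Reactants: 30 (5S,7S,9S)-5,7,9-tris(TBS-oxy)-13-(PMB-oxy)tridecanal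
Product: 31 (4S,8S,10S,12S)-8,10,12-tris(TBS-oxy)-16-(PMB-oxy)hexadec-1-en-4-ol
Conditions: B-allyldiisopinocampheylborane from (−)-α-pinene, Et2O, −78 °C; then pH 7 buffer, MeOH, 30% H2O2, 0 °C
Reagents that add atoms: B-allyldiisopinocampheylborane from (−)-α-pinene, C=CCB([C@H]1C[C@H]2C[C@@H]([C@@H]1C)C2(C)C)[C@H]1C[C@H]2C[C@@H]([C@@H]1C)C2(C)C
Why: Brown allylation (C33–C34 formed); C33 is set by the reagent, the nearest centre C29 being four carbons away.

Step 28
Reactants: 31 (4S,8S,10S,12S)-8,10,12-tris(TBS-oxy)-16-(PMB-oxy)hexadec-1-en-4-ol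
Product: 32 (4S,8S,10S,12S)-4,8,10,12-tetrakis(TBS-oxy)-16-(PMB-oxy)hexadec-1-ene
Conditions: TBSOTf, 2,6-lutidine, CH2Cl2, −78 to 0 °C
Reagents that add atoms: tert-butyldimethylsilyl triflate, CC(C)(C)[Si](C)(C)OS(=O)(=O)C(F)(F)F
Why: Standard silyl triflate protection.

Step 29
Reactants: 32 (4S,8S,10S,12S)-4,8,10,12-tetrakis(TBS-oxy)-16-(PMB-oxy)hexadec-1-ene
Product: 33 (3S,7S,9S,11S)-3,7,9,11-tetrakis(TBS-oxy)-15-(PMB-oxy)pentadecanal
Conditions: O3, CH2Cl2, −78 °C, stopped at first persistent blue; then PPh3, −78 °C to rt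
Reagents that add atoms: ozone, [O-][O+]=O
Why: Ozonolysis with reductive work-up as in step 20, giving the C35 aldehyde, used crude.

Step 30
Reactants: 33 (3S,7S,9S,11S)-3,7,9,11-tetrakis(TBS-oxy)-15-(PMB-oxy)pentadecanal
Product: 34 (3S,4R,6S,10S,12S,14S)-6,10,12,14-tetrakis(TBS-oxy)-18-(PMB-oxy)-3-methyloctadec-1-en-4-ol
Conditions: trans-2-butene, KOt-Bu, n-BuLi, THF, −78 to −45 °C; (−)-Ipc2BOMe, −78 °C; BF3·OEt2; then 33, −78 °C; pH 7 buffer, MeOH, 30% H2O2, 0 °C
Reagents that add atoms: (E)-crotyldiisopinocampheylborane from (+)-α-pinene (made in the flask from trans-2-butene), C/C=C/CB([C@@H]1C[C@@H]2C[C@H]([C@H]1C)C2(C)C)[C@@H]1C[C@@H]2C[C@H]([C@H]1C)C2(C)C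
Why: Brown crotylation (C35–C36 formed): the (E)-crotyl geometry is transmitted through the chair transition state to the anti relationship of O35 and the C36 methyl, and the isopinocampheyl groups choose the aldehyde face so that O35 is anti to O33; the free hydroxyl so formed is the one to be acylated later.

Step 31
Reactants: 34 (3S,4R,6S,10S,12S,14S)-6,10,12,14-tetrakis(TBS-oxy)-18-(PMB-oxy)-3-methyloctadec-1-en-4-ol; 35 (Z)-hex-3-ene
Product: 37 (5S,7S,9S,13S,15R,16S)-1-(PMB-oxy)-16-methyl-5,7,9,13-tetrakis(TBS-oxy)icosan-15-ol, via icosenol 36 (not isolated)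
Conditions: second-generation Grubbs catalyst (5 mol%), 35 (10 equiv), CH2Cl2, 40 °C; then solvent exchange to EtOAc, PtO2, H2 (1 atm), rt
Reagents that add atoms: none
Why: Olefin cross-metathesis of the vinyl group with an excess of a reactive symmetrical alkene adds C39–C40 (C38=C39 replaced, alkene geometry irrelevant), and platinum-catalysed hydrogenation in the same flask saturates C37=C38 without hydrogenolysis of the PMB ether; C35 and C36 are not affected.

Step 32
Reactants: 18 (3R,5R,9R,13R,17S,19E)-5,9,13,17-tetrakis(TBS-oxy)-20-iodo-3-methylicos-19-enoic acid; 37 (5S,7S,9S,13S,15R,16S)-1-(PMB-oxy)-16-methyl-5,7,9,13-tetrakis(TBS-oxy)icosan-15-ol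
Product: 39 ester of acid 18 with the C35 hydroxyl of 37 (C1–C40 seco ester with 20-iodide and 21-O-PMB), via mixed anhydride 38 (not isolated)
Conditions: 2,4,6-trichlorobenzoyl chloride, Et3N, THF, rt; then 37, DMAP, toluene, rt to 40 °C
Reagents that add atoms: 2,4,6-trichlorobenzoyl chloride (its aroyl group is carried by 38 only), O=C(Cl)c1c(Cl)cc(Cl)cc1Cl
Why: Yamaguchi esterification: the acid is activated as the hindered mixed anhydride and DMAP transfers the acyl group to the secondary C35 hydroxyl, which is flanked by the C36 branch; run intermolecularly, a slight excess of 18 can drive it, and C35 keeps its configuration because the O–acyl bond is the one formed.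

Step 33
Reactants: 39 C1–C40 seco ester with 20-iodide and 21-O-PMB
Product: 40 C1–C40 seco ester with 20-iodide and free 21-hydroxyl
Conditions: DDQ, CH2Cl2/pH 7 buffer (10:1), 0 °C
Reagents that add atoms: none
Why: Oxidative PMB cleavage by hydride abstraction from the electron-rich benzylic position; silyl ethers, ester and the electron-poor iodoalkene do not react.

Step 34
Reactants: 40 C1–C40 seco ester with 20-iodide and free 21-hydroxyl
Product: 41 C1–C40 seco ester with (19E)-20-iodide and C21 aldehyde, octakis-TBS ether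
Conditions: Dess–Martin periodinane, NaHCO3, CH2Cl2, 0 °C to rt
Reagents that add atoms: none
Why: Periodinane oxidation of the only free hydroxyl gives the C21 aldehyde under buffered conditions; the product is used at once to avoid self-condensation.

Step 35
Reactants: 41 C1–C40 seco ester with (19E)-20-iodide and C21 aldehyde, octakis-TBS ether
Product: 42 36-membered macrolactone with (19E)-alkene and free (21S)-hydroxyl, 5,9,13,17,25,27,29,33-octakis-TBS ether
Conditions: CrCl2 (8 equiv), N-[2-(4-isopropyl-4,5-dihydro-1,3-oxazol-2-yl)-6-methylphenyl]methanesulfonamide (8.8 equiv, as the single enantiomer that gives 42), Et3N, NiCl2·(2,9-dimethyl-1,10-phenanthroline) (cat.), THF/MeCN, rt; 41 added by syringe pump to about 1 mM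
Reagents that add atoms: none
Why: Nozaki–Hiyama–Kishi reaction used as a ligand-controlled asymmetric macrocyclization. Divalent chromium reduces NiCl2 to zerovalent nickel, which inserts into the C20–I bond with retention of the E geometry; the alkenyl group then passes to trivalent chromium, and the alkenylchromium, carrying the deprotonated oxazoline–sulfonamide ligand, adds to the C21 aldehyde. The closest known reaction types are nickel/chromium-mediated macrocyclizations of ω-formyl alkenyl iodides and the stoichiometric sulfonamide-ligand variant of the intermolecular coupling. The 36-membered ring closes by intramolecular 1,2-addition of C20 to the C21 carbonyl (exo attack on C=O, C20–C21 formed), favoured over oligomerization by slow addition at high dilution. C21 is the only new stereocentre; C17 and C25 are too remote to bias it, so it is controlled by the chiral ligand on chromium, which fixes the face of the coordinated aldehyde. The step needs chemoselectivity (the alkenylchromium adds only to the aldehyde, while the C1 ester and eight silyl ethers are inert), geometric fidelity (secured by the configurationally stable alkenyl–metal bonds) and facial selectivity (secured by the ligand and checked beforehand on a C17–C25 model pair).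

Step 36
Reactants: 42 36-membered macrolactone with (19E)-alkene and free (21S)-hydroxyl, octakis-TBS ether
Product: 43 saturated 36-membered macrolactone with free (21R)-hydroxyl, 5,9,13,17,25,27,29,33-octakis-TBS ether
Conditions: H2 (1 atm), 5% Rh/Al2O3, EtOAc, rt
Reagents that add atoms: none
Why: Heterogeneous hydrogenation of the disubstituted alkene; rhodium on alumina is preferred to palladium to limit allylic C–O hydrogenolysis and isomerization to the C21 ketone, and C21 keeps its configuration (the label changes from S to R only because the alkene is gone).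

Step 37
Reactants: 43 saturated 36-membered macrolactone with free (21R)-hydroxyl, octakis-TBS ether
Product: 44 (3R,5R,9R,13S,17S,21R,25S,27S,29S,33S,35R,36S)-5,9,13,17,21,25,27,29,33-nonahydroxy-3-methyl-35-[(2S)-hexan-2-yl] 36-membered lactone (target)
Conditions: HF·pyridine, pyridine, THF, 0 °C to rt
Reagents that add atoms: none
Why: Fluoride-mediated cleavage of all eight secondary TBS ethers; the buffered acidic medium avoids base-induced acyl migration from O35 to O33 and leaves the lactone intact.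

## Compound list

1 | (3R)-5-methoxy-3-methyl-5-oxopentanoic acid (methyl hydrogen (R)-3-methylglutarate) | COC(=O)C[C@H](C)CC(=O)O | starting material
2 | methyl (3R)-5-hydroxy-3-methylpentanoate | COC(=O)C[C@H](C)CCO | intermediate
3 | methyl (3R)-3-methyl-5-oxopentanoate | COC(=O)C[C@H](C)CC=O | intermediate
4 | methyl (3R,5R)-5-hydroxy-3-methyloct-7-enoate | COC(=O)C[C@H](C)C[C@H](O)CC=C | intermediate
5 | methyl (3R,5R)-5-(TBS-oxy)-3-methyloct-7-enoate | COC(=O)C[C@H](C)C[C@H](O[Si](C)(C)C(C)(C)C)CC=C | intermediate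
6 | methyl (3R,5R)-5-(TBS-oxy)-3-methyl-9-oxononanoate | COC(=O)C[C@H](C)C[C@H](O[Si](C)(C)C(C)(C)C)CCCC=O | intermediate
7 | methyl (3R,5R,9S)-5-(TBS-oxy)-9-hydroxy-3-methyldodec-11-enoate | COC(=O)C[C@H](C)C[C@H](O[Si](C)(C)C(C)(C)C)CCC[C@H](O)CC=C | intermediate
8 | methyl (3R,5R,9S)-5,9-bis(TBS-oxy)-3-methyldodec-11-enoate | COC(=O)C[C@H](C)C[C@H](O[Si](C)(C)C(C)(C)C)CCC[C@H](O[Si](C)(C)C(C)(C)C)CC=C | intermediate
9 | methyl (3R,5R,9S)-5,9-bis(TBS-oxy)-3-methyl-13-oxotridecanoate | COC(=O)C[C@H](C)C[C@H](O[Si](C)(C)C(C)(C)C)CCC[C@H](O[Si](C)(C)C(C)(C)C)CCCC=O | intermediate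
10 | methyl (3R,5R,9R,13R)-5,9-bis(TBS-oxy)-13-hydroxy-3-methylhexadec-15-enoate | COC(=O)C[C@H](C)C[C@H](O[Si](C)(C)C(C)(C)C)CCC[C@H](O[Si](C)(C)C(C)(C)C)CCC[C@@H](O)CC=C | intermediate
11 | methyl (3R,5R,9R,13R)-5,9,13-tris(TBS-oxy)-3-methylhexadec-15-enoate | COC(=O)C[C@H](C)C[C@H](O[Si](C)(C)C(C)(C)C)CCC[C@H](O[Si](C)(C)C(C)(C)C)CCC[C@@H](O[Si](C)(C)C(C)(C)C)CC=C | intermediate
12 | methyl (3R,5R,9R,13R)-5,9,13-tris(TBS-oxy)-3-methyl-17-oxoheptadecanoate | COC(=O)C[C@H](C)C[C@H](O[Si](C)(C)C(C)(C)C)CCC[C@H](O[Si](C)(C)C(C)(C)C)CCC[C@@H](O[Si](C)(C)C(C)(C)C)CCCC=O | intermediate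
13 | allenylboronic acid pinacol ester | C=C=CB1OC(C)(C)C(C)(C)O1 | starting material
14 | methyl (3R,5R,9R,13S,17S)-5,9,13-tris(TBS-oxy)-17-hydroxy-3-methylicos-19-ynoate | COC(=O)C[C@H](C)C[C@H](O[Si](C)(C)C(C)(C)C)CCC[C@H](O[Si](C)(C)C(C)(C)C)CCC[C@@H](O[Si](C)(C)C(C)(C)C)CCC[C@H](O)CC#C | intermediate
15 | methyl (3R,5R,9R,13R,17S)-5,9,13,17-tetrakis(TBS-oxy)-3-methylicos-19-ynoate | COC(=O)C[C@H](C)C[C@H](O[Si](C)(C)C(C)(C)C)CCC[C@H](O[Si](C)(C)C(C)(C)C)CCC[C@@H](O[Si](C)(C)C(C)(C)C)CCC[C@H](O[Si](C)(C)C(C)(C)C)CC#C | intermediate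
16 | (19E)-C20 alkenylzirconocene chloride derived from 15 | COC(=O)C[C@H](C)C[C@H](O[Si](C)(C)C(C)(C)C)CCC[C@H](O[Si](C)(C)C(C)(C)C)CCC[C@@H](O[Si](C)(C)C(C)(C)C)CCC[C@H](O[Si](C)(C)C(C)(C)C)C/C=C/[Zr](Cl)(C1C=CC=C1)C1C=CC=C1 | intermediate
17 | methyl (3R,5R,9R,13R,17S,19E)-5,9,13,17-tetrakis(TBS-oxy)-20-iodo-3-methylicos-19-enoate | COC(=O)C[C@H](C)C[C@H](O[Si](C)(C)C(C)(C)C)CCC[C@H](O[Si](C)(C)C(C)(C)C)CCC[C@@H](O[Si](C)(C)C(C)(C)C)CCC[C@H](O[Si](C)(C)C(C)(C)C)C/C=C/I | intermediate
18 | (3R,5R,9R,13R,17S,19E)-5,9,13,17-tetrakis(TBS-oxy)-20-iodo-3-methylicos-19-enoic acid (C1–C20 acid) | OC(=O)C[C@H](C)C[C@H](O[Si](C)(C)C(C)(C)C)CCC[C@H](O[Si](C)(C)C(C)(C)C)CCC[C@@H](O[Si](C)(C)C(C)(C)C)CCC[C@H](O[Si](C)(C)C(C)(C)C)C/C=C/I | intermediate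
19 | pentane-1,5-diol | OCCCCCO | starting material
20 | 5-(PMB-oxy)pentan-1-ol | COc1ccc(COCCCCCO)cc1 | intermediate
21 | 5-(PMB-oxy)pentanal | COc1ccc(COCCCCC=O)cc1 | intermediate
22 | (4S)-8-(PMB-oxy)oct-1-en-4-ol | COc1ccc(COCCCC[C@H](O)CC=C)cc1 | intermediate
23 | (4S)-4-(TBS-oxy)-8-(PMB-oxy)oct-1-ene | COc1ccc(COCCCC[C@H](O[Si](C)(C)C(C)(C)C)CC=C)cc1 | intermediate
24 | (3S)-3-(TBS-oxy)-7-(PMB-oxy)heptanal | COc1ccc(COCCCC[C@H](O[Si](C)(C)C(C)(C)C)CC=O)cc1 | intermediate
25 | (4R,6S)-6-(TBS-oxy)-10-(PMB-oxy)dec-1-en-4-ol | COc1ccc(COCCCC[C@H](O[Si](C)(C)C(C)(C)C)C[C@H](O)CC=C)cc1 | intermediate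
26 | (4R,6S)-4,6-bis(TBS-oxy)-10-(PMB-oxy)dec-1-ene | COc1ccc(COCCCC[C@H](O[Si](C)(C)C(C)(C)C)C[C@H](O[Si](C)(C)C(C)(C)C)CC=C)cc1 | intermediate
27 | (3S,5S)-3,5-bis(TBS-oxy)-9-(PMB-oxy)nonanal | COc1ccc(COCCCC[C@H](O[Si](C)(C)C(C)(C)C)C[C@H](O[Si](C)(C)C(C)(C)C)CC=O)cc1 | intermediate
28 | (4S,6R,8S)-6,8-bis(TBS-oxy)-12-(PMB-oxy)dodec-1-en-4-ol | COc1ccc(COCCCC[C@H](O[Si](C)(C)C(C)(C)C)C[C@H](O[Si](C)(C)C(C)(C)C)C[C@@H](O)CC=C)cc1 | intermediate
29 | (4S,6S,8S)-4,6,8-tris(TBS-oxy)-12-(PMB-oxy)dodec-1-ene | COc1ccc(COCCCC[C@H](O[Si](C)(C)C(C)(C)C)C[C@H](O[Si](C)(C)C(C)(C)C)C[C@@H](O[Si](C)(C)C(C)(C)C)CC=C)cc1 | intermediate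
30 | (5S,7S,9S)-5,7,9-tris(TBS-oxy)-13-(PMB-oxy)tridecanal | COc1ccc(COCCCC[C@H](O[Si](C)(C)C(C)(C)C)C[C@H](O[Si](C)(C)C(C)(C)C)C[C@@H](O[Si](C)(C)C(C)(C)C)CCCC=O)cc1 | intermediate
31 | (4S,8S,10S,12S)-8,10,12-tris(TBS-oxy)-16-(PMB-oxy)hexadec-1-en-4-ol | COc1ccc(COCCCC[C@H](O[Si](C)(C)C(C)(C)C)C[C@H](O[Si](C)(C)C(C)(C)C)C[C@@H](O[Si](C)(C)C(C)(C)C)CCC[C@H](O)CC=C)cc1 | intermediate
32 | (4S,8S,10S,12S)-4,8,10,12-tetrakis(TBS-oxy)-16-(PMB-oxy)hexadec-1-ene | COc1ccc(COCCCC[C@H](O[Si](C)(C)C(C)(C)C)C[C@H](O[Si](C)(C)C(C)(C)C)C[C@@H](O[Si](C)(C)C(C)(C)C)CCC[C@H](O[Si](C)(C)C(C)(C)C)CC=C)cc1 | intermediate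
33 | (3S,7S,9S,11S)-3,7,9,11-tetrakis(TBS-oxy)-15-(PMB-oxy)pentadecanal | COc1ccc(COCCCC[C@H](O[Si](C)(C)C(C)(C)C)C[C@H](O[Si](C)(C)C(C)(C)C)C[C@@H](O[Si](C)(C)C(C)(C)C)CCC[C@H](O[Si](C)(C)C(C)(C)C)CC=O)cc1 | intermediate
34 | (3S,4R,6S,10S,12S,14S)-6,10,12,14-tetrakis(TBS-oxy)-18-(PMB-oxy)-3-methyloctadec-1-en-4-ol | COc1ccc(COCCCC[C@H](O[Si](C)(C)C(C)(C)C)C[C@H](O[Si](C)(C)C(C)(C)C)C[C@@H](O[Si](C)(C)C(C)(C)C)CCC[C@H](O[Si](C)(C)C(C)(C)C)C[C@@H](O)[C@@H](C)C=C)cc1 | intermediate
35 | (Z)-hex-3-ene | CC/C=C\CC | starting material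
36 | (5S,7S,9S,13S,15R,16S,17E)-1-(PMB-oxy)-16-methyl-5,7,9,13-tetrakis(TBS-oxy)icos-17-en-15-ol (E major, geometry irrelevant) | COc1ccc(COCCCC[C@H](O[Si](C)(C)C(C)(C)C)C[C@H](O[Si](C)(C)C(C)(C)C)C[C@@H](O[Si](C)(C)C(C)(C)C)CCC[C@H](O[Si](C)(C)C(C)(C)C)C[C@@H](O)[C@@H](C)/C=C/CC)cc1 | intermediate
37 | (5S,7S,9S,13S,15R,16S)-1-(PMB-oxy)-16-methyl-5,7,9,13-tetrakis(TBS-oxy)icosan-15-ol (C21–C40 alcohol) | COc1ccc(COCCCC[C@H](O[Si](C)(C)C(C)(C)C)C[C@H](O[Si](C)(C)C(C)(C)C)C[C@@H](O[Si](C)(C)C(C)(C)C)CCC[C@H](O[Si](C)(C)C(C)(C)C)C[C@@H](O)[C@@H](C)CCCC)cc1 | intermediate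
38 | mixed anhydride of 18 with 2,4,6-trichlorobenzoic acid | O=C(OC(=O)c1c(Cl)cc(Cl)cc1Cl)C[C@H](C)C[C@H](O[Si](C)(C)C(C)(C)C)CCC[C@H](O[Si](C)(C)C(C)(C)C)CCC[C@@H](O[Si](C)(C)C(C)(C)C)CCC[C@H](O[Si](C)(C)C(C)(C)C)C/C=C/I | intermediate
39 | C1–C40 seco ester (C1–O35 ester of 18 and 37): (19E)-20-iodide, 21-O-PMB ether, 5,9,13,17,25,27,29,33-octakis-TBS ether, all centres as in 44 | I/C=C/C[C@@H](O[Si](C)(C)C(C)(C)C)CCC[C@H](O[Si](C)(C)C(C)(C)C)CCC[C@@H](O[Si](C)(C)C(C)(C)C)CCC[C@@H](O[Si](C)(C)C(C)(C)C)C[C@@H](C)CC(=O)O[C@@H]([C@@H](C)CCCC)C[C@@H](O[Si](C)(C)C(C)(C)C)CCC[C@H](O[Si](C)(C)C(C)(C)C)C[C@@H](O[Si](C)(C)C(C)(C)C)C[C@@H](O[Si](C)(C)C(C)(C)C)CCCCOCc1ccc(OC)cc1 | intermediate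
40 | C1–C40 seco ester: (19E)-20-iodide, free primary 21-hydroxyl, octakis-TBS ether, all centres as in 44 | I/C=C/C[C@@H](O[Si](C)(C)C(C)(C)C)CCC[C@H](O[Si](C)(C)C(C)(C)C)CCC[C@@H](O[Si](C)(C)C(C)(C)C)CCC[C@@H](O[Si](C)(C)C(C)(C)C)C[C@@H](C)CC(=O)O[C@@H]([C@@H](C)CCCC)C[C@@H](O[Si](C)(C)C(C)(C)C)CCC[C@H](O[Si](C)(C)C(C)(C)C)C[C@@H](O[Si](C)(C)C(C)(C)C)C[C@@H](O[Si](C)(C)C(C)(C)C)CCCCO | intermediate
41 | C1–C40 seco ester: (19E)-20-iodide, C21 aldehyde, octakis-TBS ether, all centres as in 44 (precursor of the key step) | I/C=C/C[C@@H](O[Si](C)(C)C(C)(C)C)CCC[C@H](O[Si](C)(C)C(C)(C)C)CCC[C@@H](O[Si](C)(C)C(C)(C)C)CCC[C@@H](O[Si](C)(C)C(C)(C)C)C[C@@H](C)CC(=O)O[C@@H]([C@@H](C)CCCC)C[C@@H](O[Si](C)(C)C(C)(C)C)CCC[C@H](O[Si](C)(C)C(C)(C)C)C[C@@H](O[Si](C)(C)C(C)(C)C)C[C@@H](O[Si](C)(C)C(C)(C)C)CCCC=O | intermediate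
42 | 36-membered macrolactone, (19E)-alkene, free (21S)-hydroxyl, 5,9,13,17,25,27,29,33-octakis-TBS ether, other centres as in 44 (product of the key step) | CCCC[C@H](C)[C@H]1C[C@@H](O[Si](C)(C)C(C)(C)C)CCC[C@H](O[Si](C)(C)C(C)(C)C)C[C@@H](O[Si](C)(C)C(C)(C)C)C[C@@H](O[Si](C)(C)C(C)(C)C)CCC[C@H](O)/C=C/C[C@@H](O[Si](C)(C)C(C)(C)C)CCC[C@H](O[Si](C)(C)C(C)(C)C)CCC[C@@H](O[Si](C)(C)C(C)(C)C)CCC[C@@H](O[Si](C)(C)C(C)(C)C)C[C@@H](C)CC(=O)O1 | intermediate
43 | saturated 36-membered macrolactone, free (21R)-hydroxyl, 5,9,13,17,25,27,29,33-octakis-TBS ether, all centres as in 44 | CCCC[C@H](C)[C@H]1C[C@@H](O[Si](C)(C)C(C)(C)C)CCC[C@H](O[Si](C)(C)C(C)(C)C)C[C@@H](O[Si](C)(C)C(C)(C)C)C[C@@H](O[Si](C)(C)C(C)(C)C)CCC[C@H](O)CCC[C@@H](O[Si](C)(C)C(C)(C)C)CCC[C@H](O[Si](C)(C)C(C)(C)C)CCC[C@@H](O[Si](C)(C)C(C)(C)C)CCC[C@@H](O[Si](C)(C)C(C)(C)C)C[C@@H](C)CC(=O)O1 | intermediate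
44 | (4R,6R,10R,14S,18S,22R,26S,28S,30S,34S,36R)-36-[(2S)-hexan-2-yl]-6,10,14,18,22,26,28,30,34-nonahydroxy-4-methyl-1-oxacyclohexatriacontan-2-one (ring locants; 3R,5R,9R,13S,17S,21R,25S,27S,29S,33S,35R,36S in chain locants) | CCCC[C@H](C)[C@H]1C[C@@H](O)CCC[C@H](O)C[C@@H](O)C[C@@H](O)CCC[C@H](O)CCC[C@@H](O)CCC[C@H](O)CCC[C@@H](O)CCC[C@@H](O)C[C@@H](C)CC(=O)O1 | target

## Step count and least certain steps

Total step count: 37 (steps 1–15 to acid 18, steps 16–31 to alcohol 37, steps 32–37 for union, ring closure and end game). Longest linear sequence: 22 steps (19 to 44 through steps 16–37); the acid branch from 1 is 21 steps.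

**Step 35 (key step).** The most likely failure is poor facial selectivity at C21. The aldehyde is unbranched, the chain is flexible, and the ligand on chromium acts without help from any nearby stereocentre. Competing intermolecular coupling at a 36-membered ring size is the second risk. Fallback: starting from 41, the ring is closed with CrCl2/NiCl2 without the chiral ligand (DMSO/THF, high dilution) to give 42 mixed with its C21 epimer, the (21R)-allylic alcohol F1. The mixture is oxidized with Dess–Martin periodinane to the single macrocyclic (E)-enone F2. Reduction with the (R)-methyl oxazaborolidine catalyst and catecholborane, in which the alkenyl arm acts as the large group, then sets C21 and rejoins the route at 42.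

**Step 12.** Erosion of enantioselectivity, here diastereoselectivity at C17, is the concern: unbranched aliphatic aldehydes are the weaker substrates of phosphoric acid-catalysed propargylation, and a 1,5-related C17 epimer would not be separable. Fallback: starting from 12, allylation with the (−)-α-pinene-derived allylborane as in step 6 gives the C17 homoallylic alcohol F3. Silylation gives the tetrakis-TBS alkene F4, and ozonolysis gives the C19 aldehyde F5. Takai iodo-olefination (CHI3, CrCl2, THF/dioxane) then adds C20 as the (E)-iodoalkene and rejoins the route at 17.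

**Step 31.** Incomplete cross-metathesis is possible because the alkene is allylically branched and next to a free hydroxyl; partial hydrogenolysis of the PMB ether in the same flask is the second risk. Fallback: starting from 33, the C35–C36 bond and both centres are made by a dibutylboron triflate-mediated syn-aldol reaction with (S)-4-benzyl-3-hexanoyl-1,3-oxazolidin-2-one F6 (from hexanoyl chloride and the lithiated auxiliary). This gives aldol adduct F7 with the butyl group already in place. LiBH4 removes the auxiliary to give the 1,3-diol F8, the primary hydroxyl is tosylated selectively to give F9, and LiEt3BH reduces the tosylate to the C36 methyl group, rejoining the route at 37.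

**Step 36.** Isomerization of the allylic alcohol to the C21 ketone, or hydrogenolysis of the allylic C21–O bond, can occur on the metal surface. Fallback: starting from 42, the silyl ethers are removed first with HF·pyridine to give the 19,20-unsaturated nonaol F10. Its isolated alkene is then reduced with diimide (2-nitrobenzenesulfonyl hydrazide, Et3N), a metal-free reductant that neither migrates the double bond nor cleaves C–O bonds, rejoining the route at 44.

**Step 3.** The δ-hydroxy ester 4 can close to the six-membered lactone during work-up or on silica, which would give mixtures and carry isopinocampheol into the silylation. Fallback: starting from 3, the allylation is run as before and the crude adduct is driven on purpose (catalytic PPTS, CH2Cl2) to the lactone F11, which is stable and easily purified. Methanolysis with K2CO3 in MeOH at 0 °C reopens it, and the hydroxy ester is silylated in the same operation, rejoining the route at 5.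

## Further compounds

F1 | step 35 | C21 epimer of 42: 36-membered macrolactone, (19E)-alkene, (21R)-hydroxyl, octakis-TBS ether | CCCC[C@H](C)[C@H]1C[C@@H](O[Si](C)(C)C(C)(C)C)CCC[C@H](O[Si](C)(C)C(C)(C)C)C[C@@H](O[Si](C)(C)C(C)(C)C)C[C@@H](O[Si](C)(C)C(C)(C)C)CCC[C@@H](O)/C=C/C[C@@H](O[Si](C)(C)C(C)(C)C)CCC[C@H](O[Si](C)(C)C(C)(C)C)CCC[C@@H](O[Si](C)(C)C(C)(C)C)CCC[C@@H](O[Si](C)(C)C(C)(C)C)C[C@@H](C)CC(=O)O1
F2 | step 35 | macrocyclic (19E)-en-21-one, octakis-TBS ether | CCCC[C@H](C)[C@H]1C[C@@H](O[Si](C)(C)C(C)(C)C)CCC[C@H](O[Si](C)(C)C(C)(C)C)C[C@@H](O[Si](C)(C)C(C)(C)C)C[C@@H](O[Si](C)(C)C(C)(C)C)CCCC(=O)/C=C/C[C@@H](O[Si](C)(C)C(C)(C)C)CCC[C@H](O[Si](C)(C)C(C)(C)C)CCC[C@@H](O[Si](C)(C)C(C)(C)C)CCC[C@@H](O[Si](C)(C)C(C)(C)C)C[C@@H](C)CC(=O)O1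
F3 | step 12 | methyl 5,9,13-tris(TBS-oxy)-17-hydroxy-3-methylicos-19-enoate, centres as in 44 | COC(=O)C[C@H](C)C[C@H](O[Si](C)(C)C(C)(C)C)CCC[C@H](O[Si](C)(C)C(C)(C)C)CCC[C@@H](O[Si](C)(C)C(C)(C)C)CCC[C@H](O)CC=C
F4 | step 12 | methyl 5,9,13,17-tetrakis(TBS-oxy)-3-methylicos-19-enoate, centres as in 44 | COC(=O)C[C@H](C)C[C@H](O[Si](C)(C)C(C)(C)C)CCC[C@H](O[Si](C)(C)C(C)(C)C)CCC[C@@H](O[Si](C)(C)C(C)(C)C)CCC[C@H](O[Si](C)(C)C(C)(C)C)CC=C
F5 | step 12 | methyl 5,9,13,17-tetrakis(TBS-oxy)-3-methyl-19-oxononadecanoate, centres as in 44 | COC(=O)C[C@H](C)C[C@H](O[Si](C)(C)C(C)(C)C)CCC[C@H](O[Si](C)(C)C(C)(C)C)CCC[C@@H](O[Si](C)(C)C(C)(C)C)CCC[C@H](O[Si](C)(C)C(C)(C)C)CC=O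
F6 | step 31 | (S)-4-benzyl-3-hexanoyl-1,3-oxazolidin-2-one | CCCCCC(=O)N1[C@@H](Cc2ccccc2)COC1=O
F7 | step 31 | syn-aldol adduct of 33 with F6 (C35 hydroxyl, C36 bearing butyl and the acyl oxazolidinone) | COc1ccc(COCCCC[C@H](O[Si](C)(C)C(C)(C)C)C[C@H](O[Si](C)(C)C(C)(C)C)C[C@@H](O[Si](C)(C)C(C)(C)C)CCC[C@H](O[Si](C)(C)C(C)(C)C)C[C@@H](O)[C@H](CCCC)C(=O)N2[C@@H](Cc3ccccc3)COC2=O)cc1
F8 | step 31 | 1,3-diol from F7 (C35 hydroxyl, hydroxymethyl on C36) | COc1ccc(COCCCC[C@H](O[Si](C)(C)C(C)(C)C)C[C@H](O[Si](C)(C)C(C)(C)C)C[C@@H](O[Si](C)(C)C(C)(C)C)CCC[C@H](O[Si](C)(C)C(C)(C)C)C[C@@H](O)[C@H](CCCC)CO)cc1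
F9 | step 31 | primary tosylate of F8 | COc1ccc(COCCCC[C@H](O[Si](C)(C)C(C)(C)C)C[C@H](O[Si](C)(C)C(C)(C)C)C[C@@H](O[Si](C)(C)C(C)(C)C)CCC[C@H](O[Si](C)(C)C(C)(C)C)C[C@@H](O)[C@H](CCCC)COS(=O)(=O)c2ccc(C)cc2)cc1
F10 | step 36 | (19E)-19,20-didehydro-44 (unsaturated nonaol) | CCCC[C@H](C)[C@H]1C[C@@H](O)CCC[C@H](O)C[C@@H](O)C[C@@H](O)CCC[C@H](O)/C=C/C[C@@H](O)CCC[C@H](O)CCC[C@@H](O)CCC[C@@H](O)C[C@@H](C)CC(=O)O1
F11 | step 3 | (4R,6R)-4-methyl-6-(prop-2-en-1-yl)oxan-2-one | O=C1C[C@H](C)C[C@@H](CC=C)O1
A1 | alternative 1 | C2-symmetric C6–C24 diene with free 9,21-diol and 13,17-bis-TBS ether | C=CC[C@H](O)CCC[C@@H](O[Si](C)(C)C(C)(C)C)CCC[C@H](O[Si](C)(C)C(C)(C)C)CCC[C@@H](O)CC=C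
A2 | alternative 2 | C1–C40 chain with (Z)-C23=C24 alkene inside an eight-membered O21,O25-diisopropylsilylene ring, O35-PMB ether, methyl ester | CCCC[C@H](C)[C@H](OCc1ccc(OC)cc1)C[C@@H](O[Si](C)(C)C(C)(C)C)CCC[C@H](O[Si](C)(C)C(C)(C)C)C[C@@H](O[Si](C)(C)C(C)(C)C)C[C@@H]2/C=C\C[C@H](O[Si](C(C)C)(C(C)C)O2)CCC[C@@H](O[Si](C)(C)C(C)(C)C)CCC[C@H](O[Si](C)(C)C(C)(C)C)CCC[C@@H](O[Si](C)(C)C(C)(C)C)CCC[C@@H](O[Si](C)(C)C(C)(C)C)C[C@@H](C)CC(=O)OC
A3 | alternative 3 | protected C1–C40 chain with C27 dithiane, O25-TBS ether and free C29 hydroxyl | CCCC[C@H](C)[C@H](OCc1ccc(OC)cc1)C[C@@H](O[Si](C)(C)C(C)(C)C)CCC[C@H](O)CC1(SCCCS1)C[C@@H](O[Si](C)(C)C(C)(C)C)CCC[C@H](O[Si](C)(C)C(C)(C)C)CCC[C@@H](O[Si](C)(C)C(C)(C)C)CCC[C@H](O[Si](C)(C)C(C)(C)C)CCC[C@@H](O[Si](C)(C)C(C)(C)C)CCC[C@@H](O[Si](C)(C)C(C)(C)C)C[C@@H](C)CCOCc1ccc(OC)cc1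
A4 | alternative 3 | 2-(tert-butyldimethylsilyl)-1,3-dithiane | CC(C)(C)[Si](C)(C)C1SCCCS1
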